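All runs stem from a simulated flask for an exercise; scatter was added.

At early times the readings already hold crystals: in the amber run at 0.500 min the target, crystals counted, stands at 6.3 % and the crystals at 1.9 %. My bench rule of thumb for these isothermal flasks is that, once crystals stand in the solution, it keeps a fixed dissolved c(target) and whatever is made beyond it comes out as crystals.

| flask | starting material | reagent in the second phase | remark | time | volume of the second phase over the first |
|---|---|---|---|---|---|
| ochre | 24 mM | 1 equiv | run made earlier |  |  |
| amber | 24 mM | 1.5 equiv | run made earlier |  |  |
| green | 48 mM | 2 equiv | run made earlier |  |  |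
| flask | 24 mM | 2.00 equiv |  | 6.0 min | 0.25 |

- ochre (time / min: target / %, crystals / %, starting material / %): 0.833: 9.2, 5.5, 94.2; 2.00: 25.3, 22.3, 74.6; 4.00: 41.9, 39.0, 56.4; 6.00: 51.5, 47.6, 44.7
- amber (time / min: target / %, crystals / %, starting material / %): 0.500: 6.3, 1.9, 94.9; 1.00: 16.9, 12.0, 83.7; 2.50: 42.5, 39.3, 52.8; 6.00: 68.0, 64.6, 25.9
- green (time / min: target / %, crystals / %, starting material / %): 1.50: 49.8, 47.3, 46.2; 3.00: 73.6, 75.5, 18.7; 5.00: 86.2, 84.4, 4.3; 6.00: 87.6, 85.4, 4.0

(each reading ± 1 percentage point)

- amounts and yields of target count crystals too
- in the second phase: reagent in the second phase; everything else is in the first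
- charges count per volume of the first phase; a concentration in a rate is the amount of a species over the volume of its own phase; every rate counts per litre of the first phase
- given per volume of solution although it is solid: crystals
- the earlier runs hold the two phases in the same ratio of volumes as the flask asked about

* amount of target and crystals together at 6.0 min, in percent of the starting material charged
* concentration of target in solution at 6.0 min, in percent of saturation

Target minus crystals at the last reading, times the charge, gives 0.936 mM in ochre, 0.816 mM in amber and 1.06 mM in green, although the green charge is twice the ochre one. I take their mean, 0.936 mM, as my ceiling, my reading of the solubility limit, which carries the scatter of both columns. For the flask I bracket y between amber, with less reagent, at 68.0 %, and green, with the same equivalents at the higher concentration, at 87.6 %, and I commit to the midpoint, 77.8 %, with c(target) near 100% of saturation. The rule reaches its border as target made over the ceiling nears one, and on my midpoint that ratio for the flask is 19.9, far above it.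

The forecast gives 77 % (73 % to 81 %) and 102 % of saturation (90 % to 118 %), holding that “the solution sits at saturation”. The flask gives 76.7 % and 108 %.

    reagent in the reaction phase ⇌ reagent in the second phase, rate k1*([reagent in the reaction phase] - [reagent in the second phase]/K1) per volume of the first phase (partition coefficient = 6.00, kL = 0.0140 s⁻¹)
    starting material + reagent in the reaction phase ⇌ target (K = 48.0 M⁻¹, k = 0.690 M⁻¹ s⁻¹)
    reagent in the reaction phase + target → over-reacted product (k = 0.750 M⁻¹ s⁻¹)
    crystals ⇌ target, rate k4*(cs4 - [target]) while solid is left; crystals form when [target] > cs4 (solubility = 0.570 mM, k = 0.230 s⁻¹)

Taking the ceiling's 3.90 % of the charge from 76.7 % leaves 72.8 % for crystals, and the flask holds 74.1 % at 6.00 min. There the exchange between starting material with reagent in the reaction phase and dissolved target relaxes with a half-life of 0.494 min, shorter than the 1.6 min half-life of dissolved target towards over-reacted product, and both are short against 6.0 min. In the neighbour charged with 6.0 mM, taking the ceiling's 15.6 % of the charge from its target of 21.2 % leaves 5.60 % for crystals, but that neighbour ends with crystals at 11.6 % and starting material at 70.2 %.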